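## Retrosynthetic overview

1. Ring 2 (the methoxy peroxyketal dioxine) is opened last at its C3–O bond: a 6-exo peroxy-Michael addition of the C6 hydroperoxy methyl ketal 12 onto the (2E)-enoate. Compound 12 comes from the (Z)-enone 11 with H2O2/MeOH.
2. Key step: one-flask double singlet-oxygenation of the achiral furyl diene 7. [4+2] addition across the (E,E)-diene closes ring 1 (the propyl dioxine, cis). [4+2] addition across the furan breaks its aromaticity and, after Me2S, releases the ring-locked (Z)-4-oxo-enal, which a Wittig reagent extends to the (2E,4Z)-dienoate.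
3. Compound 7 is assembled from furan, allyl bromide and (E)-hex-2-enal (Takai iodide, B-alkyl Suzuki coupling).
4. Ring order: ring 1 (step 4), then ring 2 (step 7). Absolute configuration: ring 1 by resolution of the first chiral intermediate 10; C3 of ring 2 by catalyst control; C6 by separating the epimer pair 13 and re-equilibrating the unwanted epimer with acid (step 8).

Assumption: the resolution in step 5 and the epimer separation with recycling in step 8 are each counted as a step, racemic compounds 8–10 are named and drawn as the enantiomer that is carried forward, and the squaramide of step 7 is taken to deliver 3R (its quinidine-derived pseudo-enantiomer is used if the first run shows the opposite sense).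

## Route

Step 1
Reactants: 1 furan
Product: 3 2-allylfuran, via 2-furyllithium 2 (not isolated)
Conditions: n-BuLi, THF, −78 → 0 °C; allyl bromide, −78 °C → rt
Reagents that add atoms: allyl bromide, C=CCBr; n-butyllithium, [Li]CCCC (its lithium is held only in 2)
Why: α-lithiation of furan and SN2 allylation of the resulting 2-furyllithium (heteroaryllithium alkylation); no stereocentre is formed.

Step 2
Reactants: 4 (E)-hex-2-enal
Product: 5 (1E,3E)-1-iodohepta-1,3-diene
Conditions: CHI3, CrCl2, THF/1,4-dioxane (1:6), 0 °C → rt, dark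
Reagents that add atoms: iodoform, IC(I)I
Why: Takai olefination, in which the gem-dichromium carbenoid formed from CHI3 and divalent chromium adds to the aldehyde and eliminates to the (E)-vinyl iodide (about 8:1 E/Z expected in dioxane-rich solvent) without touching the existing (E)-alkene.

Step 3
Reactants: 3 2-allylfuran; 5 (1E,3E)-1-iodohepta-1,3-diene
Product: 7 2-[(4E,6E)-deca-4,6-dien-1-yl]furan, via B-alkyl-9-BBN adduct 6 (not isolated)
Conditions: 9-BBN, THF, 0 °C → rt; then 5, PdCl2(dppf) (5 mol %), Ph3As, Cs2CO3, DMF/H2O, rt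
Reagents that add atoms: 9-borabicyclo[3.3.1]nonane, B1C2CCCC1CCC2 (its boron is held only in 6)
Why: anti-Markovnikov hydroboration of the terminal alkene followed by B-alkyl Suzuki–Miyaura coupling, in which zerovalent palladium inserts into the C–I bond and couples with retention of both diene geometries (any minor 4Z isomer is removed on AgNO3-impregnated silica).

Step 4
Reactants: 7 2-[(4E,6E)-deca-4,6-dien-1-yl]furan
Product: 10 methyl (2E,4Z)-6-oxo-9-[(3R,6S)-6-propyl-3,6-dihydro-1,2-dioxin-3-yl]nona-2,4-dienoate (racemate), via methoxy hydroperoxide 8 (not isolated), via keto-enal 9 (not isolated)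
Conditions: O2, 5,10,15,20-tetraphenylporphyrin (0.5 mol %), white LED, CH2Cl2/MeOH (9:1), −78 °C then 0 °C; Me2S, −78 °C → rt; Ph3P=CHCO2Me, CH2Cl2, 0 °C
Reagents that add atoms: oxygen, O=O; methanol, CO (held only in 8); methyl (triphenylphosphoranylidene)acetate, COC(=O)C=P(c1ccccc1)(c1ccccc1)c1ccccc1
Why: two singlet-oxygen [4+2] cycloadditions in one flask followed by an E-selective Wittig reaction: suprafacial addition to the s-cis (E,E)-diene closes ring 1 with its two alkyl groups cis (racemic), while addition across the furan 2,5-positions and methanolysis dearomatise the heterocycle to 8, which Me2S (inert to dialkyl peroxides) reduces to the (Z)-4-oxo-enal 9 that the stabilised ylide intercepts at the aldehyde only, so the 4Z geometry comes from the furan ring and the 2E geometry from the ylide.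

Step 5
Reactants: 10 methyl (2E,4Z)-6-oxo-9-[(3R,6S)-6-propyl-3,6-dihydro-1,2-dioxin-3-yl]nona-2,4-dienoate (racemate)
Product: 11 methyl (2E,4Z)-6-oxo-9-[(3R,6S)-6-propyl-3,6-dihydro-1,2-dioxin-3-yl]nona-2,4-dienoate (single enantiomer)
Conditions: preparative SFC, amylose tris(3,5-dimethylphenylcarbamate) phase, CO2/i-PrOH, 30 °C
Reagents that add atoms: none
Why: chromatographic resolution on a chiral stationary phase, which works because 10 carries only the two ring 1 stereocentres, so its enantiomers separate as two peaks and the (3R,6S) antipode (assigned by vibrational circular dichroism) is carried on; this sets the absolute configuration of ring 1.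

Step 6
Reactants: 11 methyl (2E,4Z)-6-oxo-9-[(3R,6S)-6-propyl-3,6-dihydro-1,2-dioxin-3-yl]nona-2,4-dienoate
Product: 12 methyl (2E,4Z)-6-hydroperoxy-6-methoxy-9-[(3R,6S)-6-propyl-3,6-dihydro-1,2-dioxin-3-yl]nona-2,4-dienoate (1:1 at C6)
Conditions: urea·H2O2, Sc(OTf)3 (10 mol %), MeOH, 0 °C
Reagents that add atoms: hydrogen peroxide (as urea–hydrogen peroxide), OO; methanol, CO
Why: Lewis acid-catalysed hydroperoxyketalisation, in which Sc(OTf)3 activates the twisted (Z)-enone carbonyl towards methanol and the resulting oxocarbenium ion is captured by H2O2, giving the C6 hydroperoxy methyl ketal as both epimers without base, so the enoate is not yet attacked.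

Step 7
Reactants: 12 methyl (2E,4Z)-6-hydroperoxy-6-methoxy-9-[(3R,6S)-6-propyl-3,6-dihydro-1,2-dioxin-3-yl]nona-2,4-dienoate
Product: 13 methyl 2-[(3R)-6-methoxy-6-{3-[(3R,6S)-6-propyl-3,6-dihydro-1,2-dioxin-3-yl]propyl}-3,6-dihydro-1,2-dioxin-3-yl]acetate (pair of C6 epimers, about 1:1)
Conditions: 3-{[3,5-bis(trifluoromethyl)phenyl]amino}-4-{[(8α,9S)-6′-methoxycinchonan-9-yl]amino}cyclobut-3-ene-1,2-dione (10 mol %), toluene, −20 °C; short SiO2 plug to remove the catalyst
Reagents that add atoms: none
Why: Proposed new method: the quinuclidine nitrogen deprotonates the hydroperoxide while the squaramide N–H pair binds the ester carbonyl, so the peroxy anion adds 6-exo-trig to one face of the (E)-enoate and the quinuclidinium ion protonates the ester enolate before it can attack the O–O bond, which sets C3 as R under catalyst control in both C6 epimers of 12 and therefore gives 13 as the 6S/6R pair in the 1:1 ratio inherited from 12; the closest known reaction types are the Et2NH-promoted intramolecular peroxy-Michael addition of hydroperoxy ketals to enoates and squaramide-catalysed intramolecular oxa-Michael additions.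

Step 8
Reactants: 13 methyl 2-[(3R)-6-methoxy-6-{3-[(3R,6S)-6-propyl-3,6-dihydro-1,2-dioxin-3-yl]propyl}-3,6-dihydro-1,2-dioxin-3-yl]acetate (pair of C6 epimers)
Product: 14 methyl 2-[(3R,6S)-6-methoxy-6-{3-[(3R,6S)-6-propyl-3,6-dihydro-1,2-dioxin-3-yl]propyl}-3,6-dihydro-1,2-dioxin-3-yl]acetate (target)
Conditions: SiO2 chromatography (hexane/EtOAc), 6S epimer collected; 6R fraction: camphorsulfonic acid (10 mol %), MeOH, rt, then SiO2 again (repeated)
Reagents that add atoms: methanol, CO (replaces the C6 methoxy group in the recycled portion)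
Why: separation of diastereomers followed by acid-catalysed ketal equilibration: the two epimers differ in the relative configuration within ring 2 and separate on silica, and the acid ionises the allylic peroxy ketal of the 6R epimer to a peroxycarbenium ion that methanol recaptures on either face, which epimerises C6 only (C3 and ring 1 are untouched) to a mixture of comparable amounts of both epimers (each can hold the methoxy group pseudoaxial), so repeated cycles funnel 13 into the 6S epimer.

## Compound list

1 | furan | c1ccoc1 | starting material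
2 | 2-furyllithium | [Li]c1ccco1 | intermediate (not isolated)
3 | 2-allylfuran | C=CCc1ccco1 | intermediate
4 | (E)-hex-2-enal | CCC/C=C/C=O | starting material
5 | (1E,3E)-1-iodohepta-1,3-diene | CCC/C=C/C=C/I | intermediate
6 | 9-[3-(furan-2-yl)propyl]-9-borabicyclo[3.3.1]nonane | c1coc(CCCB2C3CCCC2CCC3)c1 | intermediate (not isolated)
7 | 2-[(4E,6E)-deca-4,6-dien-1-yl]furan | CCC/C=C/C=C/CCCc1ccco1 | intermediate
8 | 5-hydroperoxy-2-methoxy-2-{3-[(3R,6S)-6-propyl-3,6-dihydro-1,2-dioxin-3-yl]propyl}-2,5-dihydrofuran (racemic in ring 1, dihydrofuran centres mixed) | CCC[C@H]1C=C[C@@H](CCCC2(OC)C=CC(OO)O2)OO1 | intermediate (not isolated)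
9 | (2Z)-4-oxo-7-[(3R,6S)-6-propyl-3,6-dihydro-1,2-dioxin-3-yl]hept-2-enal (racemate) | CCC[C@H]1C=C[C@@H](CCCC(=O)/C=C\C=O)OO1 | intermediate (not isolated)
10 | methyl (2E,4Z)-6-oxo-9-[(3R,6S)-6-propyl-3,6-dihydro-1,2-dioxin-3-yl]nona-2,4-dienoate (racemate, cis ring 1) | CCC[C@H]1C=C[C@@H](CCCC(=O)/C=C\C=C\C(=O)OC)OO1 | intermediate
11 | methyl (2E,4Z)-6-oxo-9-[(3R,6S)-6-propyl-3,6-dihydro-1,2-dioxin-3-yl]nona-2,4-dienoate (single enantiomer) | CCC[C@H]1C=C[C@@H](CCCC(=O)/C=C\C=C\C(=O)OC)OO1 | intermediate
12 | methyl (2E,4Z)-6-hydroperoxy-6-methoxy-9-[(3R,6S)-6-propyl-3,6-dihydro-1,2-dioxin-3-yl]nona-2,4-dienoate (both C6 epimers) | CCC[C@H]1C=C[C@@H](CCCC(OC)(OO)/C=C\C=C\C(=O)OC)OO1 | intermediate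
13 | methyl 2-[(3R)-6-methoxy-6-{3-[(3R,6S)-6-propyl-3,6-dihydro-1,2-dioxin-3-yl]propyl}-3,6-dihydro-1,2-dioxin-3-yl]acetate (pair of C6 epimers) | CCC[C@H]1C=C[C@@H](CCCC2(OC)C=C[C@@H](CC(=O)OC)OO2)OO1 | intermediate
14 | methyl 2-[(3R,6S)-6-methoxy-6-{3-[(3R,6S)-6-propyl-3,6-dihydro-1,2-dioxin-3-yl]propyl}-3,6-dihydro-1,2-dioxin-3-yl]acetate | CCC[C@H]1C=C[C@@H](CCC[C@@]2(OC)C=C[C@@H](CC(=O)OC)OO2)OO1 | target

## Step count and risks

Total step count: 8 (six bond-forming steps, one resolution, and one epimer separation with acid recycling). Longest linear sequence: 7 steps from furan (steps 1, 3, 4, 5, 6, 7, 8); step 2 is the side branch.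

**Risk 1, step 4.** The diene may give ene hydroperoxides beside the [4+2] adduct. The (Z)-enal may isomerise before the ylide traps it. The ylide may act as a base on ring 1 (Kornblum–DeLaMare opening). The fallback separates the two singlet-oxygen events so that ring 1 never meets Me2S or ylide. It sets out from 7. Photooxygenation at −78 °C only (tetraphenylporphyrin, O2, CH2Cl2/MeOH), where the furan reacts about a hundred times faster than the diene, gives 2-[(4E,6E)-deca-4,6-dien-1-yl]-5-hydroperoxy-2-methoxy-2,5-dihydrofuran F1. Me2S reduces it to (2Z,8E,10E)-4-oxotetradeca-2,8,10-trienal F2, and the ylide converts this to methyl (2E,4Z,10E,12E)-6-oxohexadeca-2,4,10,12-tetraenoate F3, which is isolated. Ring 1 is then closed in a separate photooxygenation (methylene blue, O2, red LED, CH2Cl2, 0 °C), in which the electron-poor dienoate is inert. The fallback comes back to the route at 10.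

**Risk 2, step 6.** The Lewis acid may isomerise the (Z)-enone, methanol or H2O2 may add in conjugate fashion, a gem-dihydroperoxide may form in place of the mixed ketal, or the allylic hydroperoxy ketal may undergo Hock-type cleavage. The fallback closes ring 2 at the hemiketal stage and methylates afterwards. It sets out from 11. Anhydrous ethereal H2O2 and the squaramide of step 7 (toluene, −20 °C) let the hydroperoxy hemiketal form reversibly and close by the same peroxy-Michael addition. This gives methyl 2-[(3R)-6-hydroxy-6-{3-[(3R,6S)-6-propyl-3,6-dihydro-1,2-dioxin-3-yl]propyl}-3,6-dihydro-1,2-dioxin-3-yl]acetate F4, whose C6 epimers interconvert. Methanol with catalytic camphorsulfonic acid then exchanges OH for OMe through the allylic peroxycarbenium ion and gives both C6 methoxy epimers. The fallback comes back at 13 and skips 12.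

**Risk 3, step 7.** The catalyst may give low facial selectivity at C3, above all for the C6 epimer of 12 in which substrate and catalyst preferences are mismatched. An uncatalysed background cyclisation may compete, or the amine may open ring 1 by Kornblum–DeLaMare rearrangement. The fallback gives up catalyst control and obtains the C3 configuration by separation. It sets out from 12. Cyclisation with catalytic Et2NH in CF3CH2OH at rt gives all four ring 2 stereoisomers: the two epimers of 13, methyl 2-[(3S,6R)-6-methoxy-6-{3-[(3R,6S)-6-propyl-3,6-dihydro-1,2-dioxin-3-yl]propyl}-3,6-dihydro-1,2-dioxin-3-yl]acetate F5 and methyl 2-[(3S,6S)-6-methoxy-6-{3-[(3R,6S)-6-propyl-3,6-dihydro-1,2-dioxin-3-yl]propyl}-3,6-dihydro-1,2-dioxin-3-yl]acetate F6. Silica separates by relative configuration within ring 2, so the 6S epimer of 13 elutes together with F5 and the 6R epimer of 13 together with F6. HPLC on a chiral phase then separates the 6S epimer of 13 from F5, which are diastereomers because ring 1 is already fixed. The fallback comes back at 14.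

## Further compounds

F1 | step 4 | 2-[(4E,6E)-deca-4,6-dien-1-yl]-5-hydroperoxy-2-methoxy-2,5-dihydrofuran | CCC/C=C/C=C/CCCC1(OC)C=CC(OO)O1
F2 | step 4 | (2Z,8E,10E)-4-oxotetradeca-2,8,10-trienal | CCC/C=C/C=C/CCCC(=O)/C=C\C=O
F3 | step 4 | methyl (2E,4Z,10E,12E)-6-oxohexadeca-2,4,10,12-tetraenoate | CCC/C=C/C=C/CCCC(=O)/C=C\C=C\C(=O)OC
F4 | step 6 | methyl 2-[(3R)-6-hydroxy-6-{3-[(3R,6S)-6-propyl-3,6-dihydro-1,2-dioxin-3-yl]propyl}-3,6-dihydro-1,2-dioxin-3-yl]acetate | CCC[C@H]1C=C[C@@H](CCCC2(O)C=C[C@@H](CC(=O)OC)OO2)OO1
F5 | step 7 | methyl 2-[(3S,6R)-6-methoxy-6-{3-[(3R,6S)-6-propyl-3,6-dihydro-1,2-dioxin-3-yl]propyl}-3,6-dihydro-1,2-dioxin-3-yl]acetate | CCC[C@H]1C=C[C@@H](CCC[C@]2(OC)C=C[C@H](CC(=O)OC)OO2)OO1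
F6 | step 7 | methyl 2-[(3S,6S)-6-methoxy-6-{3-[(3R,6S)-6-propyl-3,6-dihydro-1,2-dioxin-3-yl]propyl}-3,6-dihydro-1,2-dioxin-3-yl]acetate | CCC[C@H]1C=C[C@@H](CCC[C@@]2(OC)C=C[C@H](CC(=O)OC)OO2)OO1
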